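The central benzene ring carries four contiguous carbon substituents (C1 methide carbon, C2 aryl, C5 CH2OH, C6 alkynyl). The route builds this ring instead of decorating it. The C5 hydroxymethyl oxygen and the future C6 alkyne carbon are joined as a temporary ester that tethers a 5-arylpentadienol to a 4,4-diaryl-4-hydroxybutynoate. An intramolecular Diels–Alder reaction and dehydrogenation should then deliver the arene with all four substituents regiodefined, the triarylcarbinol included. The lactone, a ring absent from the target, is afterwards cut by reduction and one-carbon homologation, so that its carbonyl carbon becomes the ring-bound alkyne carbon.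

Key step: step 6

Remark: the target SMILES has no stereodescriptor and no stereocentre, and the two oxygenated rings on the methide carbon interchange by quinone methide/phenol tautomerism, so the compound is treated as achiral and no enantioselective step is planned; compounds 1, 2, 5, 7, 14 and the Ohira–Bestmann reagent are taken as catalogue materials.

Step 1
Reactants: 1 4-(methoxymethoxy)benzaldehyde; 2 triethyl 4-phosphonocrotonate
Product: 3 ethyl (2E,4E)-5-[4-(methoxymethoxy)phenyl]penta-2,4-dienoate
Conditions: LiHMDS, THF, −78 °C → rt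
Reagents that add atoms: none
Why: Vinylogous Horner–Wadsworth–Emmons olefination of an aromatic aldehyde with the stabilised γ-phosphonocrotonate anion should give the thermodynamically preferred 2E,4E-dienoate.

Step 2
Reactants: 3 ethyl (2E,4E)-5-[4-(methoxymethoxy)phenyl]penta-2,4-dienoate
Product: 4 (2E,4E)-5-[4-(methoxymethoxy)phenyl]penta-2,4-dien-1-ol
Conditions: DIBAL-H (2.2 equiv), CH2Cl2, −78 °C; Rochelle salt
Reagents that add atoms: none
Why: DIBAL-H 1,2-reduction of a conjugated ester gives the allylic alcohol and leaves the diene geometry and the MOM acetal untouched.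

Step 3
Reactants: 4 (2E,4E)-5-[4-(methoxymethoxy)phenyl]penta-2,4-dien-1-ol; 5 propiolic acid
Product: 6 (2E,4E)-5-[4-(methoxymethoxy)phenyl]penta-2,4-dien-1-yl propiolate
Conditions: DCC, DMAP (cat.), CH2Cl2, −20 → 0 °C
Reagents that add atoms: none
Why: Steglich esterification at low temperature acylates the primary allylic alcohol faster than it can add to the ynoate or ionise.

Step 4
Reactants: 7 4,4'-dihydroxybenzophenone
Product: 8 4,4'-bis(methoxymethoxy)benzophenone
Conditions: MOMCl (2.5 equiv), i-Pr2NEt, CH2Cl2, 0 °C → rt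
Reagents that add atoms: chloromethyl methyl ether (MOMCl), COCCl
Why: O-alkylation of the phenols gives MOM ethers, which survive all later basic, hydridic and thermal steps and fall in the acid needed at the end.

Step 5
Reactants: 6 (2E,4E)-5-[4-(methoxymethoxy)phenyl]penta-2,4-dien-1-yl propiolate; 8 4,4'-bis(methoxymethoxy)benzophenone
Product: 9 (2E,4E)-5-[4-(methoxymethoxy)phenyl]penta-2,4-dien-1-yl 4-hydroxy-4,4-bis[4-(methoxymethoxy)phenyl]but-2-ynoate
Conditions: 6, LiHMDS, THF, −78 °C; then 8, −78 → −40 °C; AcOH quench at −78 °C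
Reagents that add atoms: none
Why: Carbonyl alkynylation: the lithium acetylide of the propiolate adds 1,2 to the diaryl ketone, and the cold acidic quench should prevent retro-addition; the new carbinol carbon is not stereogenic.

Step 6
Reactants: 9 (2E,4E)-5-[4-(methoxymethoxy)phenyl]penta-2,4-dien-1-yl 4-hydroxy-4,4-bis[4-(methoxymethoxy)phenyl]but-2-ynoate
Product: 11 7-{hydroxybis[4-(methoxymethoxy)phenyl]methyl}-6-[4-(methoxymethoxy)phenyl]isobenzofuran-1(3H)-one, via cis-dihydrophthalide cycloadduct 10 (not isolated)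
Conditions: PhMe (0.01 M), BHT (cat.), 150 °C, sealed tube; then DDQ (1.1 equiv), rt
Reagents that add atoms: none
Why: Heating populates the s-cis ester conformer, in which the (E,E)-diene and the ester-conjugated alkyne should undergo a concerted, asynchronous thermal [4+2] cycloaddition (type 1 intramolecular Diels–Alder); DDQ then removes the two doubly allylic hydrogens of the cyclohexa-1,4-diene and makes the sequence irreversible. The closest known reaction type is the thermal intramolecular Diels–Alder reaction of pentadienyl acrylates, propiolates and acetylenedicarboxylates to fused γ-lactones, followed by dehydrogenation to phthalides. Two rings close: the six-membered carbocycle by the [4+2] itself and the five-membered lactone as the fused tether ring (three-atom tether, bicyclo[4.3.0] mode; a bridged mode is out of reach). The two sp3 centres of 10 (C3a and C6) form cis by suprafacial addition to the E,E-diene and are erased on aromatisation, so no stereocontrol is needed. The selectivity required is regiochemical and the tether secures it: the CH2O-bearing diene terminus must bond to the carbonyl-bound alkyne carbon, hence the aryl-bearing terminus to the carbinol-bearing carbon, which places CH2O, C=O, C(OH)Ar2 and aryl on four contiguous ring carbons in the order of the target. The residual risk is steric (aryl next to the triarylcarbinol carbon), but the alkyne substituent lies in the plane of the forming ring and the bond to that carbon can form late.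

Step 7
Reactants: 11 7-{hydroxybis[4-(methoxymethoxy)phenyl]methyl}-6-[4-(methoxymethoxy)phenyl]isobenzofuran-1(3H)-one
Product: 13 {2-ethynyl-3-(hydroxymethyl)-6-[4-(methoxymethoxy)phenyl]phenyl}bis[4-(methoxymethoxy)phenyl]methanol, via lactol 12 (not isolated)
Conditions: DIBAL-H (2.5 equiv), CH2Cl2, −78 °C; then MeOH, K2CO3, Ohira–Bestmann reagent, −78 °C → rt
Reagents that add atoms: dimethyl (1-diazo-2-oxopropyl)phosphonate (Ohira–Bestmann reagent), CC(=O)C(=[N+]=[N-])P(=O)(OC)OC
Why: One-pot half-reduction of the lactone and Seyferth–Gilbert/Ohira–Bestmann homologation of the open hydroxy-aldehyde form of the lactol should turn the lactone carbonyl carbon into the ring-bound alkyne carbon and release the CH2OH group.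

Step 8
Reactants: 13 {2-ethynyl-3-(hydroxymethyl)-6-[4-(methoxymethoxy)phenyl]phenyl}bis[4-(methoxymethoxy)phenyl]methanol; 14 4-iodophenol
Product: 15 {2-[(4-hydroxyphenyl)ethynyl]-3-(hydroxymethyl)-6-[4-(methoxymethoxy)phenyl]phenyl}bis[4-(methoxymethoxy)phenyl]methanol
Conditions: PdCl2(PPh3)2 (cat.), CuI (cat.), Et3N, THF, rt
Reagents that add atoms: none
Why: Sonogashira coupling of a terminal alkyne with an aryl iodide runs at room temperature and tolerates the free phenol and both alcohols.

Step 9
Reactants: 15 {2-[(4-hydroxyphenyl)ethynyl]-3-(hydroxymethyl)-6-[4-(methoxymethoxy)phenyl]phenyl}bis[4-(methoxymethoxy)phenyl]methanol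
Product: 16 selaginellin
Conditions: 2 M HCl, MeOH/THF, 40 °C; aq. NaHCO3 work-up
Reagents that add atoms: none
Why: Acid cleaves the three MOM acetals and ionises the doubly p-oxygenated triarylcarbinol, and loss of a phenolic proton from the cation (E1 dehydration) should give the p-quinone methide, the form in which the compound exists.

Compound list
1 | 4-(methoxymethoxy)benzaldehyde | COCOc1ccc(C=O)cc1 | starting material
2 | triethyl 4-phosphonocrotonate | CCOC(=O)/C=C/CP(=O)(OCC)OCC | starting material
3 | ethyl (2E,4E)-5-[4-(methoxymethoxy)phenyl]penta-2,4-dienoate | CCOC(=O)/C=C/C=C/c1ccc(OCOC)cc1 | intermediate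
4 | (2E,4E)-5-[4-(methoxymethoxy)phenyl]penta-2,4-dien-1-ol | OC/C=C/C=C/c1ccc(OCOC)cc1 | intermediate
5 | propiolic acid | C#CC(=O)O | starting material
6 | (2E,4E)-5-[4-(methoxymethoxy)phenyl]penta-2,4-dien-1-yl propiolate | C#CC(=O)OC/C=C/C=C/c1ccc(OCOC)cc1 | intermediate
7 | 4,4'-dihydroxybenzophenone | O=C(c1ccc(O)cc1)c1ccc(O)cc1 | starting material
8 | 4,4'-bis(methoxymethoxy)benzophenone | O=C(c1ccc(OCOC)cc1)c1ccc(OCOC)cc1 | intermediate
9 | (2E,4E)-5-[4-(methoxymethoxy)phenyl]penta-2,4-dien-1-yl 4-hydroxy-4,4-bis[4-(methoxymethoxy)phenyl]but-2-ynoate | COCOc1ccc(/C=C/C=C/COC(=O)C#CC(O)(c2ccc(OCOC)cc2)c2ccc(OCOC)cc2)cc1 | intermediate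
10 | cis-7-{hydroxybis[4-(methoxymethoxy)phenyl]methyl}-6-[4-(methoxymethoxy)phenyl]-3a,6-dihydroisobenzofuran-1(3H)-one (racemic, 3a-H and 6-H cis, one enantiomer drawn) | O=C1OC[C@@H]2C=C[C@H](c3ccc(OCOC)cc3)C(C(O)(c3ccc(OCOC)cc3)c3ccc(OCOC)cc3)=C12 | intermediate (not isolated)
11 | 7-{hydroxybis[4-(methoxymethoxy)phenyl]methyl}-6-[4-(methoxymethoxy)phenyl]isobenzofuran-1(3H)-one | O=C1OCc2ccc(-c3ccc(OCOC)cc3)c(C(O)(c3ccc(OCOC)cc3)c3ccc(OCOC)cc3)c12 | intermediate
12 | 7-{hydroxybis[4-(methoxymethoxy)phenyl]methyl}-6-[4-(methoxymethoxy)phenyl]-1,3-dihydroisobenzofuran-1-ol (lactol, equilibrating epimers, centre unassigned) | OC1OCc2ccc(-c3ccc(OCOC)cc3)c(C(O)(c3ccc(OCOC)cc3)c3ccc(OCOC)cc3)c12 | intermediate (not isolated)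
13 | {2-ethynyl-3-(hydroxymethyl)-6-[4-(methoxymethoxy)phenyl]phenyl}bis[4-(methoxymethoxy)phenyl]methanol | OCc1ccc(-c2ccc(OCOC)cc2)c(C(O)(c2ccc(OCOC)cc2)c2ccc(OCOC)cc2)c1C#C | intermediate
14 | 4-iodophenol | Oc1ccc(I)cc1 | starting material
15 | {2-[(4-hydroxyphenyl)ethynyl]-3-(hydroxymethyl)-6-[4-(methoxymethoxy)phenyl]phenyl}bis[4-(methoxymethoxy)phenyl]methanol | OCc1ccc(-c2ccc(OCOC)cc2)c(C(O)(c2ccc(OCOC)cc2)c2ccc(OCOC)cc2)c1C#Cc1ccc(O)cc1 | intermediate
16 | selaginellin, 4-[(4-hydroxyphenyl){2-[(4-hydroxyphenyl)ethynyl]-3-(hydroxymethyl)-6-(4-hydroxyphenyl)phenyl}methylidene]cyclohexa-2,5-dien-1-one | O=C1C=CC(=C(c2ccc(O)cc2)c2c(-c3ccc(O)cc3)ccc(CO)c2C#Cc2ccc(O)cc2)C=C1 | target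

Total step count: 9. Longest linear sequence: 8 steps (1, 2, 3, 5, 6, 7, 8, 9); step 4 is a one-step side branch.

Steps most likely to fail

Step 6 (key step). The ester tether prefers its s-trans conformation and the carbinol-bearing alkyne carbon is crowded, so cycloaddition may be slower than thermal ionisation or retro-alkynylation of the propargylic carbinol. The fallback uses a doubly activated, less hindered dienophile and adds the second aryl group afterwards. It sets out from 6 and 1. LiHMDS and aldehyde 1 should give the racemic propargylic alcohol (2E,4E)-5-[4-(methoxymethoxy)phenyl]penta-2,4-dien-1-yl 4-hydroxy-4-[4-(methoxymethoxy)phenyl]but-2-ynoate F1, and MnO2 should oxidise it to the 4-aryl-4-oxobut-2-ynoate F2. As an acetylenedicarbonyl-type dienophile, this should cyclise near 80 °C to the cis cycloadduct F3, which DDQ dehydrogenates to 7-[4-(methoxymethoxy)benzoyl]-6-[4-(methoxymethoxy)phenyl]isobenzofuran-1(3H)-one F4. 4-(Methoxymethoxy)phenylmagnesium bromide F5 (from 1-bromo-4-(methoxymethoxy)benzene and Mg), with LaCl3·2LiCl at −78 °C, should then add to the ketone in preference to the lactone, and the route is rejoined at 11.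

Step 5. The ester-stabilised lithium acetylide may add too slowly to the electron-rich diaryl ketone and decompose or revert on warming. The fallback makes the carbinol with an unstabilised acetylide and forms the ester last; it sets out from 8 and 4. Ethynylmagnesium bromide (THF, 0 °C) should add to 8 to give 1,1-bis[4-(methoxymethoxy)phenyl]prop-2-yn-1-ol F6. Its dianion (n-BuLi, 2.1 equiv, −78 °C) is carboxylated with CO2 to 4-hydroxy-4,4-bis[4-(methoxymethoxy)phenyl]but-2-ynoic acid F7. Steglich esterification of F7 with dienol 4 (DCC, cat. DMAP) rejoins the route at 9.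

Step 7. Over-reduction may occur, or the hindered hydroxy-aldehyde may stay locked as a cyclic hemiacetal with the neighbouring tertiary alkoxide so that homologation stalls; the alkoxide may also cyclise onto the new alkyne under base. The fallback avoids the aldehyde and brings in both alkyne carbons with their aryl group at once; it sets out from 11. 4-(Methoxymethoxy)benzylmagnesium chloride F8 (from the benzyl chloride and Mg) should add once to the lactone to give the hemiketal 1-[4-(methoxymethoxy)benzyl]-7-{hydroxybis[4-(methoxymethoxy)phenyl]methyl}-6-[4-(methoxymethoxy)phenyl]-1,3-dihydroisobenzofuran-1-ol F9. PPTS (cat., toluene, 4 Å MS) should dehydrate it to the (Z)-1-arylidene-1,3-dihydroisobenzofuran F10. Vinyl deprotonation with n-BuLi/KOt-Bu at −78 °C and anti β-elimination of the benzylic alkoxide should open the ring to the tetrakis-MOM diarylalkyne diol F11, which unveils the triple bond and the CH2OH together. The conditions of step 9 then convert F11 into 16.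

Further compounds
F1 | step 6 | (2E,4E)-5-[4-(methoxymethoxy)phenyl]penta-2,4-dien-1-yl 4-hydroxy-4-[4-(methoxymethoxy)phenyl]but-2-ynoate (racemic) | COCOc1ccc(/C=C/C=C/COC(=O)C#CC(O)c2ccc(OCOC)cc2)cc1
F2 | step 6 | (2E,4E)-5-[4-(methoxymethoxy)phenyl]penta-2,4-dien-1-yl 4-[4-(methoxymethoxy)phenyl]-4-oxobut-2-ynoate | COCOc1ccc(/C=C/C=C/COC(=O)C#CC(=O)c2ccc(OCOC)cc2)cc1
F3 | step 6 | cis-7-[4-(methoxymethoxy)benzoyl]-6-[4-(methoxymethoxy)phenyl]-3a,6-dihydroisobenzofuran-1(3H)-one (racemic, one enantiomer drawn) | O=C1OC[C@@H]2C=C[C@H](c3ccc(OCOC)cc3)C(C(=O)c3ccc(OCOC)cc3)=C12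
F4 | step 6 | 7-[4-(methoxymethoxy)benzoyl]-6-[4-(methoxymethoxy)phenyl]isobenzofuran-1(3H)-one | O=C1OCc2ccc(-c3ccc(OCOC)cc3)c(C(=O)c3ccc(OCOC)cc3)c12
F5 | step 6 | 4-(methoxymethoxy)phenylmagnesium bromide | COCOc1ccc([Mg]Br)cc1
F6 | step 5 | 1,1-bis[4-(methoxymethoxy)phenyl]prop-2-yn-1-ol | C#CC(O)(c1ccc(OCOC)cc1)c1ccc(OCOC)cc1
F7 | step 5 | 4-hydroxy-4,4-bis[4-(methoxymethoxy)phenyl]but-2-ynoic acid | OC(=O)C#CC(O)(c1ccc(OCOC)cc1)c1ccc(OCOC)cc1
F8 | step 7 | 4-(methoxymethoxy)benzylmagnesium chloride | COCOc1ccc(C[Mg]Cl)cc1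
F9 | step 7 | 1-[4-(methoxymethoxy)benzyl]-7-{hydroxybis[4-(methoxymethoxy)phenyl]methyl}-6-[4-(methoxymethoxy)phenyl]-1,3-dihydroisobenzofuran-1-ol (racemic hemiketal) | OC1(Cc2ccc(OCOC)cc2)OCc2ccc(-c3ccc(OCOC)cc3)c(C(O)(c3ccc(OCOC)cc3)c3ccc(OCOC)cc3)c12
F10 | step 7 | (Z)-1-[4-(methoxymethoxy)benzylidene]-7-{hydroxybis[4-(methoxymethoxy)phenyl]methyl}-6-[4-(methoxymethoxy)phenyl]-1,3-dihydroisobenzofuran | COCOc1ccc(/C=C2\OCc3ccc(-c4ccc(OCOC)cc4)c(C(O)(c4ccc(OCOC)cc4)c4ccc(OCOC)cc4)c32)cc1
F11 | step 7 | {3-(hydroxymethyl)-2-{[4-(methoxymethoxy)phenyl]ethynyl}-6-[4-(methoxymethoxy)phenyl]phenyl}bis[4-(methoxymethoxy)phenyl]methanol | OCc1ccc(-c2ccc(OCOC)cc2)c(C(O)(c2ccc(OCOC)cc2)c2ccc(OCOC)cc2)c1C#Cc1ccc(OCOC)cc1
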